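## Structural features

The target is a linear trimer of three 2,3-cis-flavan-3-ol (epigallocatechin) units, called T (upper), M (middle) and B (lower); each unit is a chroman (benzo ring A fused to pyran ring C) with a 3,4,5-trihydroxyphenyl ring B on C2 and an oxygen on C3. The units are joined by two C(sp3)–C(aryl) bonds, C4 of T to C8 of M and C4 of M to C8 of B, and the C3 oxygen of M carries a galloyl ester. There are eight stereocentres: C2 and C3 of every unit (aryl and oxygen cis, 2R,3R as in the tea catechins) and C4 of T and of M, each trans to the neighbouring C3 oxygen (4β), so T and M each hold three contiguous centres and B holds two. The free compound is fragile: eighteen phenols on seven electron-rich rings oxidise in air and base, the two doubly benzylic interflavan bonds ionise under acid, C2 epimerises under base by opening of ring C, and there is one aryl ester. T and M map directly onto natural epigallocatechin and its gallate, so the real difficulty is joining the units at C8 and not C6 with 4β configuration and, in the plan followed here, building ring C of B from scratch with cis C2/C3 and the right absolute sense next to a large chiral substituent. The feature used for that is the unsubstituted C4 methylene of B between C4a of ring A and the cis C2/C3 pair: O1–C8a–C4a–C4 is a latent o-quinone methide and C3=C2 with ring B a Z-alkene, so O1–C2 and C3–C4 can form in one cycloaddition with the C3 oxygen arriving as a C–B bond.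

## Logic of the disconnections

19 from 18: only unmasking. All eighteen O–benzyl bonds and the C8–Br bond of unit T are cut by hydrogen in one operation. This lets every earlier step run on robust ethers; it demands that nothing else in 18 is reducible and that the ester and the benzylic C–O and C–C bonds of the flavans survive.

18 from 15 and 17: the C4(T)–C8(M) bond is cut, the bond that a C4 cation and an electron-rich ring A form naturally. The trimer falls into a dimer and a monomer that carries all stereocentres of T but one. The forward step needs attack by C8 of unit M in preference to C6 of M and C6 of B, on the β face of the cation, and an electrophile that cannot condense with itself; hence the bromine on C8 of 17.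

17 from 16, and 16 from 2: functional-group changes only (C4–O by hydride abstraction, C8–Br). The C2 and C3 centres of T come unchanged from 2; the C3 hydroxyl stays free so that no deprotection competes with the gallate later.

15 from 14: the C3–O bond of unit B is traced back to a C3–B bond, because boron is what the ring-forming step can deliver. The forward oxidation must go with retention and must spare the gallate.

14 from 9 and 12 through 13: O1–C2 and C3–C4 of ring C of B are cut together. One step then gives a ring, two stereocentres and the full carbon skeleton of the M–B dimer from two pieces of similar size. The forward step must put oxygen on the benzylic carbon, add suprafacially to a Z-alkene (cis), choose one alkene face, and avoid capture of 13 by other arenes.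

12 from 11, and 11 from 10: the C–B bond is cut back to a terminal alkyne (trans-hydroboration sets Z) and the alkyne to an aldehyde by one-carbon homologation.

9 from 8, and 8 from 7: after alcohol-to-aldehyde adjustment, the C4–C4a bond of unit B is cut. The carbon is introduced after the interflavan bond, at the single remaining position ortho to the phenol, so its place is unambiguous and the preceding coupling can use an unencumbered, electron-rich phenol.

7 from 5 and 6: the C4(M)–C8(B) bond is cut. This reduces the precursor to unit M with a leaving group on C4 and a simple symmetric phenol; the forward step must go ortho to the hydroxyl and give 4β, which the substituents on the α face and participation of the C3 ester should secure.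

5 from 4: the C4–O bond is cut back to the C4 methylene by hydride abstraction; the forward step must oxidise only the position activated by the ring A oxygens.

4 from 2 and 3: the acyl C–O bond of the gallate is cut. Unit M then rests on the same benzylated monomer as unit T, and the galloyl group arrives already protected, so no aryl ester is exposed to an alkylation base. The forward acylation must reach the hindered axial C3 hydroxyl without touching C2.

2 from 1: five O–benzyl bonds. Both stereocentres come intact from 1; the forward step must alkylate the phenols and leave the secondary alcohol free.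

## Other disconnections considered

Alternative 1: The cut is the C4a–C8a bond of ring A of unit B. Ring A is folded last from an acyclic keto ester A1 that already carries unit M on C2 and the protected C2/C3 diol of the future ring C at the far end of the chain.
- Forward step: two equivalents of a strong amide base remove the C2 proton and the γ-proton at C6 of the vinylogous ester; C6 attacks the ester carbon (6-exo-trig Claisen closure), methoxide leaves and the dione enolises to resorcinol A2. Its C8a hydroxyl later closes ring C on C2 with inversion.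
- In its favour: the place of M on ring A is fixed by the chain, so the ortho/para question of step 4 does not arise; this is better than the chosen plan. C2 and C3 of B come from reagent-controlled chain chemistry of known reliability, also better than an unproven catalyst-controlled cycloaddition.
- Against it here: A1 is hard to reach, since M must sit on the hindered, epimerisable C2 of a β-keto ester. The strong base excludes the gallate, so M needs a silyl ether that is exchanged later. The second deprotonation must occur at C6 and not at C4. A2 has two free phenols flanking M that must be told apart.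
- Comparison: on structure the plans are equal (both build B de novo and attach T last). On mechanism the folding is known chemistry and the chosen key step is not. On step economy the folding is clearly longer than the four steps that lead from 7 to 15.

Alternative 2: The cut is the C4–C4a bond of unit T (with O1–C2 as a lactol). T is grown on C8 of M from enal A3 and phenol 6.
- Forward step: a chiral secondary amine converts A3 into an iminium ion, 6 adds through its ortho carbon to the β-carbon and the phenolic hydroxyl closes the hemiacetal, giving lactol A4 with C4 of T set by the catalyst.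
- In its favour: organocatalytic phenol alkylation–hemiacetalisation with enals is an established reaction type, better precedent than the chosen key step. The T–M bond is on C8 of M by construction, so the C8/C6 question of step 13 disappears; also an advantage.
- Against it here: the β-carbon of A3 bears the trioxygenated ring A of M, a strong donor that makes the iminium ion a weak, reversible acceptor. A4 holds only C4 of T; ring B, the C3 hydroxyl and two more stereocentres must be added with 2,3-cis-3,4-trans control relative to a centre set first, whereas 1 brings all of this ready-made. M in A4 still lacks its bond to B and its gallate.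
- Comparison: both plans sacrifice one natural unit (equal), but here it is T, whose C4 centre the chosen plan gets for nothing in step 13. Mechanistically the alternative is firmer at its key step and weaker afterwards. It is clearly longer.

Alternative 3: The cut removes three bonds of ring A of unit M (C8–C8a, C6–C7, C4a–C8a). The ring is assembled from cyclobutenone A5 and siloxyalkyne A6, which hangs on C4 of T.
- Forward step: heating opens A5 to a vinylketene; [2+2] addition to A6, 4π opening, 6π electrocyclisation and tautomerisation give phenol A7 (Danheiser benzannulation).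
- In its favour: T is on C8 by construction and the three ring A oxygens emerge differentiated, better regiocontrol than any Friedel–Crafts step of the chosen plan. The cascade is thermal and neutral and is known for siloxyalkynes, so its key step has better precedent.
- Against it here: ring C of M, its three stereocentres and the gallate, which the chosen plan has in 4 after two steps from 1 and 3, must be rebuilt from the cinnamyl chain of A7 (dihydroxylation, ring closure, inversion to 2,3-cis). C4 of M must then be oxidised and coupled to the lower unit, the C3 hydroxyl galloylated and a silyl ether exchanged for benzyl. A6 needs C4-alkynylation of T and conversion into the ynol ether, and its propargylic, benzylic C4 centre must survive heating.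
- Comparison: the chosen plan keeps M intact and does de novo work only on the simplest unit. The late M–B coupling of the alternative is the same type of step as step 4 but on a much larger intermediate. Step economy strongly favours the chosen plan.

Key step: step 9

Remarks on the chemistry (assumptions and design decisions):
- α/β refer to the usual flavan drawing; 4β means trans to the C3 oxygen. The SMILES strings are authoritative for configuration.
- Assumption: 3 and 6 are taken as commercial compounds.
- Assumption: the enantiomer of the phosphoric acid, TRIP = 3,3'-bis(2,4,6-triisopropylphenyl)-1,1'-binaphthyl-2,2'-diyl hydrogen phosphate, chosen so that 14 is formed, is taken as the matched catalyst for the M-bearing methide.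
- Unit M is assembled from 2 and the protected acid 3. One benzylated monomer then serves units M and T, and the aryl ester is never present while phenols are alkylated under base.
- The one-carbon unit of the salicyl alcohol is introduced after the interflavan bond. A formyl-substituted phenol would be a weaker nucleophile than ring A of electrophile 5 itself and would invite self-condensation of 5.
- Unit T is used with a free C3 hydroxyl (an acyl group could not be removed next to the gallate) and with bromine on C8, which stops self-condensation and leaves in the last step.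
- For the side chain drawn in A2, the acyclic ester A1 must have nine chain carbons (a non-4-enoate).

## Route

Step 1
Reactants: 1 (−)-epigallocatechin (EGC, 2R,3R)
Product: 2 5,7,3',4',5'-penta-O-benzyl-EGC (C3 hydroxyl free; 2R,3R)
Conditions: BnBr (5.5 equiv), K2CO3, DMF, 0 °C → rt, argon
Reagents that add atoms: benzyl bromide, BrCc1ccccc1
Why: Williamson etherification selective for the five phenols, since carbonate does not deprotonate the secondary alcohol; low temperature and exclusion of air limit C-benzylation of ring A and base-induced epimerisation at C2, and no stereocentre is touched.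

Step 2
Reactants: 2 5,7,3',4',5'-penta-O-benzyl-EGC; 3 3,4,5-tris(benzyloxy)benzoic acid
Product: 4 octa-O-benzyl-EGCG (3-O-[3,4,5-tris(benzyloxy)benzoyl] ester of 2; 2R,3R)
Conditions: DCC, DMAP (cat.), CH2Cl2, rt
Reagents that add atoms: none
Why: Steglich esterification: the carbodiimide activates the acid and DMAP transfers the acyl group to the hindered axial C3 hydroxyl under neutral conditions; the C3–O bond is not broken, so the configuration is kept, and C2 is not exposed to base.

Step 3
Reactants: 4 octa-O-benzyl-EGCG
Product: 5 octa-O-benzyl-4β-(2-ethoxyethoxy)-EGCG (C4 ether trans to the C3 gallate)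
Conditions: DDQ, 2-ethoxyethanol, CH2Cl2, rt
Reagents that add atoms: 2-ethoxyethanol, CCOCCO
Why: Oxidative benzylic etherification: DDQ abstracts hydride from C4, and the cation (stabilised by the ring A oxygens) is captured by the alcohol on the β face, away from the C2 aryl group and the C3 ester on the α face; the C4 configuration is not critical because the ether is ionised again in step 4.

Step 4
Reactants: 5 octa-O-benzyl-4β-(2-ethoxyethoxy)-EGCG; 6 3,5-bis(benzyloxy)phenol (4 equiv)
Product: 7 2-(octa-O-benzyl-EGCG-4β-yl)-3,5-bis(benzyloxy)phenol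
Conditions: TMSOTf (0.2 equiv), CH2Cl2, −78 → −30 °C; Et3N quench
Reagents that add atoms: none
Why: Friedel–Crafts alkylation of a phenol by a flavan-4-yl cation: the α face of the C4 cation is covered by the C2 aryl group and the bridging gallate carbonyl, so the arene enters from the β face and C4 becomes 4β (3,4-trans). Attack ortho to the hydroxyl is expected because the two ortho carbons are less hindered than the carbon between the two benzyloxy groups, and the excess of 6 suppresses twofold alkylation and self-condensation through ring A of 5.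

Step 5
Reactants: 7 2-(octa-O-benzyl-EGCG-4β-yl)-3,5-bis(benzyloxy)phenol
Product: 8 4,6-bis(benzyloxy)-2-hydroxy-3-(octa-O-benzyl-EGCG-4β-yl)benzaldehyde
Conditions: MgCl2, Et3N, (CH2O)n, THF, 65 °C
Reagents that add atoms: paraformaldehyde (as formaldehyde), C=O
Why: Magnesium-mediated ortho-formylation of a phenol (Casnati–Skattebøl): the magnesium phenoxide delivers formaldehyde only to the one free ortho carbon and a second formaldehyde takes up hydride to give the aldehyde; the fully benzylated rings of M form no phenoxide and stay untouched, and the ester is stable to the anhydrous amine.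

Step 6
Reactants: 8 4,6-bis(benzyloxy)-2-hydroxy-3-(octa-O-benzyl-EGCG-4β-yl)benzaldehyde
Product: 9 3,5-bis(benzyloxy)-2-(hydroxymethyl)-6-(octa-O-benzyl-EGCG-4β-yl)phenol
Conditions: NaBH4, THF/MeOH, 0 °C; neutral work-up, used at once
Reagents that add atoms: none
Why: Chemoselective borohydride reduction of the aryl aldehyde; the gallate ester is not reduced at 0 °C, and the product is kept away from acid because it ionises easily to the quinone methide.

Step 7
Reactants: 10 3,4,5-tris(benzyloxy)benzaldehyde
Product: 11 1,2,3-tris(benzyloxy)-5-ethynylbenzene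
Conditions: dimethyl (1-diazo-2-oxopropyl)phosphonate, K2CO3, MeOH/THF, rt
Reagents that add atoms: dimethyl (1-diazo-2-oxopropyl)phosphonate, COP(=O)(OC)C(=[N+]=[N-])C(C)=O
Why: Seyferth–Gilbert homologation in the Ohira–Bestmann variant converts the aldehyde into the terminal alkyne under mild carbonate conditions that leave benzyl ethers alone.

Step 8
Reactants: 11 1,2,3-tris(benzyloxy)-5-ethynylbenzene
Product: 12 (Z)-2-[3,4,5-tris(benzyloxy)phenyl]ethenylboronic acid pinacol ester
Conditions: pinacolborane, [Rh(cod)Cl]2 (cat.), P(iPr)3, Et3N, cyclohexane, rt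
Reagents that add atoms: pinacolborane, [H]B1OC(C)(C)C(C)(C)O1
Why: Rhodium-catalysed anti-Markovnikov trans-hydroboration of a terminal alkyne: the reaction passes through a rhodium vinylidene, so boron and the aryl group end up cis and the Z geometry needed for the cis ring is set here.

Step 9
Reactants: 9 3,5-bis(benzyloxy)-2-(hydroxymethyl)-6-(octa-O-benzyl-EGCG-4β-yl)phenol; 12 (Z)-2-[3,4,5-tris(benzyloxy)phenyl]ethenylboronic acid pinacol ester (3 equiv)
Product: 14 M–B dimer boronate (octa-O-benzyl-EGCG-(4β→8)-linked penta-O-benzyl-2,3-cis-flavan bearing pinacolboryl in place of the C3 oxygen; aryl group and boron both α), via o-quinone methide 13 (not isolated)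
Conditions: TRIP (10 mol%, using the enantiomer that gives the drawn configuration), 5 Å MS, toluene, 0 °C → rt, slow addition of 9
Reagents that add atoms: none
Why: Proposed new method: the phosphoric acid protonates the benzylic hydroxyl of 9, water leaves with help from the ortho and para benzyloxy groups, and the o-quinone methide 13 stays hydrogen-bonded to the chiral phosphate through its carbonyl oxygen; the closest known reaction type is the Brønsted acid-catalysed inverse-electron-demand oxa-Diels–Alder reaction of o-quinone methides with styrenes to 2-arylchromans, chiral phosphoric acid variants included, whereas an alkenylboronate as the 2π partner is not established. The boron-bearing carbon of 12 attacks the methide carbon (C3–C4) while positive charge builds on the benzylic carbon, stabilised by the para-benzyloxyaryl group, and the ring oxygen closes on that carbon (O1–C2) in the same asynchronous event. Ring C of unit B is thus closed in a [4+2] mode (4π oxa-diene of 13 plus the 2π alkene), both bonds formed suprafacially on each partner, not by stepwise closure of a tethered chain. The relative configuration of the new centres C2 and C3 is dictated by the Z geometry of 12: suprafacial addition places aryl and boron cis. Their absolute configuration (aryl and boron both α) is decided by which alkene face meets the methide, to be controlled by the phosphate, which shields one face of the hydrogen-bonded methide, acting together with the stereogenic M unit on C8 next to the reacting oxygen. The step needs regioselectivity (oxygen to the benzylic carbon), which the electron-rich aryl group of 12 secures, cis selectivity, which requires ring closure to outrun rotation in the benzylic cation, and chemoselectivity over Friedel–Crafts capture of 13 by ring A of unit M, which the excess of 12 and the slow addition of 9 address. Because unit M is chiral, a wrong-face adduct is a diastereomer and can be removed by chromatography.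

Step 10
Reactants: 14 M–B dimer boronate
Product: 15 octa-O-benzyl-EGCG-(4β→8)-[5,7,3',4',5'-penta-O-benzyl-EGC] (unit B 2R,3R, C3 hydroxyl free)
Conditions: NaBO3·4H2O, THF/H2O, rt
Reagents that add atoms: sodium perborate tetrahydrate, [Na+].[Na+].O[B-]1(O)OO[B-](O)(O)OO1
Why: Perborate oxidation of a secondary alkylboronate: C3 migrates from boron to oxygen with retention, so the hydroxyl is cis to the C2 aryl group as in epigallocatechin; the near-neutral conditions spare the gallate and no free phenol is present.

Step 11
Reactants: 2 5,7,3',4',5'-penta-O-benzyl-EGC (second portion of the material from step 1)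
Product: 16 8-bromo-5,7,3',4',5'-penta-O-benzyl-EGC
Conditions: NBS, CH2Cl2, −78 °C → rt
Reagents that add atoms: N-bromosuccinimide, O=C1CCC(=O)N1Br
Why: Electrophilic aromatic bromination goes to C8 (next to the ring oxygen) and not to C6, which is flanked by two benzyloxy groups; the bromine blocks the only strongly nucleophilic carbon of this unit for step 13 and is removed in step 14.

Step 12
Reactants: 16 8-bromo-5,7,3',4',5'-penta-O-benzyl-EGC
Product: 17 8-bromo-5,7,3',4',5'-penta-O-benzyl-4β-(2-ethoxyethoxy)-EGC
Conditions: DDQ, 2-ethoxyethanol, CH2Cl2, rt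
Reagents that add atoms: 2-ethoxyethanol, CCOCCO
Why: Oxidative benzylic etherification as in step 3; the alcohol adds to the C4 cation on the β face because the cis C2 aryl group and C3 hydroxyl occupy the α face.

Step 13
Reactants: 15 octa-O-benzyl-EGCG-(4β→8)-[penta-O-benzyl-EGC]; 17 8-bromo-penta-O-benzyl-4β-(2-ethoxyethoxy)-EGC (1.3 equiv)
Product: 18 [8-bromo-penta-O-benzyl-EGC]-(4β→8)-[octa-O-benzyl-EGCG]-(4β→8)-[penta-O-benzyl-EGC] (eighteen benzyl ethers, one aryl bromide)
Conditions: TMSOTf (0.2 equiv), CH2Cl2, −78 → −40 °C; Et3N quench
Reagents that add atoms: none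
Why: Lewis acid-catalysed interflavan Friedel–Crafts coupling: the C4 cation from 17 is attacked on its β face (aryl and hydroxyl block the α face) by C8 of unit M, the only free ring A carbon next to a ring oxygen, whereas C6 of M and C6 of B lie between two benzyloxy groups; 17 cannot condense with itself because its C8 is brominated.

Step 14
Reactants: 18 protected, brominated trimer
Product: 19 target, EGC-(4β→8)-EGCG-(4β→8)-EGC
Conditions: H2 (1 atm), Pd(OH)2/C, Et3N (2 equiv), THF/MeOH/H2O, rt; filtration, Sephadex LH-20
Reagents that add atoms: none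
Why: Catalytic hydrogenolysis cleaves the eighteen benzyl ethers and the aryl C–Br bond in one operation; triethylamine binds the hydrogen bromide so that the acid-labile interflavan bonds are safe, and the ester and all stereocentres are untouched.

## Compound list

1 | (−)-epigallocatechin (EGC) | O[C@@H]1Cc2c(O)cc(O)cc2O[C@@H]1c1cc(O)c(O)c(O)c1 | starting material
2 | 5,7,3',4',5'-penta-O-benzyl-EGC | O[C@@H]1Cc2c(OCc9ccccc9)cc(OCc9ccccc9)cc2O[C@@H]1c1cc(OCc9ccccc9)c(OCc9ccccc9)c(OCc9ccccc9)c1 | intermediate
3 | 3,4,5-tris(benzyloxy)benzoic acid | OC(=O)c1cc(OCc2ccccc2)c(OCc2ccccc2)c(OCc2ccccc2)c1 | starting material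
4 | octa-O-benzyl-EGCG | O=C(O[C@@H]1Cc2c(OCc9ccccc9)cc(OCc9ccccc9)cc2O[C@@H]1c1cc(OCc9ccccc9)c(OCc9ccccc9)c(OCc9ccccc9)c1)c1cc(OCc9ccccc9)c(OCc9ccccc9)c(OCc9ccccc9)c1 | intermediate
5 | octa-O-benzyl-4β-(2-ethoxyethoxy)-EGCG | O=C(O[C@@H]1[C@@H](OCCOCC)c2c(OCc9ccccc9)cc(OCc9ccccc9)cc2O[C@@H]1c1cc(OCc9ccccc9)c(OCc9ccccc9)c(OCc9ccccc9)c1)c1cc(OCc9ccccc9)c(OCc9ccccc9)c(OCc9ccccc9)c1 | intermediate
6 | 3,5-bis(benzyloxy)phenol | Oc1cc(OCc2ccccc2)cc(OCc2ccccc2)c1 | starting material
7 | 2-(octa-O-benzyl-EGCG-4β-yl)-3,5-bis(benzyloxy)phenol | Oc1cc(OCc9ccccc9)cc(OCc9ccccc9)c1[C@H]3c4c(OCc9ccccc9)cc(OCc9ccccc9)cc4O[C@H](c4cc(OCc9ccccc9)c(OCc9ccccc9)c(OCc9ccccc9)c4)[C@@H]3OC(=O)c3cc(OCc9ccccc9)c(OCc9ccccc9)c(OCc9ccccc9)c3 | intermediate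
8 | 4,6-bis(benzyloxy)-2-hydroxy-3-(octa-O-benzyl-EGCG-4β-yl)benzaldehyde | O=Cc1c(OCc9ccccc9)cc(OCc9ccccc9)c([C@H]3c4c(OCc9ccccc9)cc(OCc9ccccc9)cc4O[C@H](c4cc(OCc9ccccc9)c(OCc9ccccc9)c(OCc9ccccc9)c4)[C@@H]3OC(=O)c3cc(OCc9ccccc9)c(OCc9ccccc9)c(OCc9ccccc9)c3)c1O | intermediate
9 | 3,5-bis(benzyloxy)-2-(hydroxymethyl)-6-(octa-O-benzyl-EGCG-4β-yl)phenol | OCc1c(OCc9ccccc9)cc(OCc9ccccc9)c([C@H]3c4c(OCc9ccccc9)cc(OCc9ccccc9)cc4O[C@H](c4cc(OCc9ccccc9)c(OCc9ccccc9)c(OCc9ccccc9)c4)[C@@H]3OC(=O)c3cc(OCc9ccccc9)c(OCc9ccccc9)c(OCc9ccccc9)c3)c1O | intermediate
10 | 3,4,5-tris(benzyloxy)benzaldehyde | O=Cc1cc(OCc2ccccc2)c(OCc2ccccc2)c(OCc2ccccc2)c1 | starting material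
11 | 1,2,3-tris(benzyloxy)-5-ethynylbenzene | C#Cc1cc(OCc2ccccc2)c(OCc2ccccc2)c(OCc2ccccc2)c1 | intermediate
12 | (Z)-2-[3,4,5-tris(benzyloxy)phenyl]ethenylboronic acid pinacol ester | CC1(C)OB(OC1(C)C)/C=C\c1cc(OCc2ccccc2)c(OCc2ccccc2)c(OCc2ccccc2)c1 | intermediate
13 | o-quinone methide: 3,5-bis(benzyloxy)-6-methylidene-2-(octa-O-benzyl-EGCG-4β-yl)cyclohexa-2,4-dien-1-one | C=C1C(OCc9ccccc9)=CC(OCc9ccccc9)=C([C@H]3c4c(OCc9ccccc9)cc(OCc9ccccc9)cc4O[C@H](c4cc(OCc9ccccc9)c(OCc9ccccc9)c(OCc9ccccc9)c4)[C@@H]3OC(=O)c3cc(OCc9ccccc9)c(OCc9ccccc9)c(OCc9ccccc9)c3)C1=O | intermediate (not isolated)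
14 | M–B dimer boronate (pinacolboryl in place of the C3 oxygen of unit B, aryl and boron cis, both α) | CC1(C)OB(OC1(C)C)[C@@H]1Cc2c(OCc9ccccc9)cc(OCc9ccccc9)c([C@H]3c4c(OCc9ccccc9)cc(OCc9ccccc9)cc4O[C@H](c4cc(OCc9ccccc9)c(OCc9ccccc9)c(OCc9ccccc9)c4)[C@@H]3OC(=O)c3cc(OCc9ccccc9)c(OCc9ccccc9)c(OCc9ccccc9)c3)c2O[C@@H]1c1cc(OCc9ccccc9)c(OCc9ccccc9)c(OCc9ccccc9)c1 | intermediate
15 | octa-O-benzyl-EGCG-(4β→8)-[5,7,3',4',5'-penta-O-benzyl-EGC] | O[C@@H]1Cc2c(OCc9ccccc9)cc(OCc9ccccc9)c([C@H]3c4c(OCc9ccccc9)cc(OCc9ccccc9)cc4O[C@H](c4cc(OCc9ccccc9)c(OCc9ccccc9)c(OCc9ccccc9)c4)[C@@H]3OC(=O)c3cc(OCc9ccccc9)c(OCc9ccccc9)c(OCc9ccccc9)c3)c2O[C@@H]1c1cc(OCc9ccccc9)c(OCc9ccccc9)c(OCc9ccccc9)c1 | intermediate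
16 | 8-bromo-5,7,3',4',5'-penta-O-benzyl-EGC | O[C@@H]1Cc2c(OCc9ccccc9)cc(OCc9ccccc9)c(Br)c2O[C@@H]1c1cc(OCc9ccccc9)c(OCc9ccccc9)c(OCc9ccccc9)c1 | intermediate
17 | 8-bromo-5,7,3',4',5'-penta-O-benzyl-4β-(2-ethoxyethoxy)-EGC | O[C@@H]1[C@@H](OCCOCC)c2c(OCc9ccccc9)cc(OCc9ccccc9)c(Br)c2O[C@@H]1c1cc(OCc9ccccc9)c(OCc9ccccc9)c(OCc9ccccc9)c1 | intermediate
18 | [8-bromo-penta-O-benzyl-EGC]-(4β→8)-[octa-O-benzyl-EGCG]-(4β→8)-[penta-O-benzyl-EGC] | O=C(O[C@@H]1[C@@H](c2c(OCc9ccccc9)cc(OCc9ccccc9)c3c2O[C@H](c2cc(OCc9ccccc9)c(OCc9ccccc9)c(OCc9ccccc9)c2)[C@H](O)C3)c2c(OCc9ccccc9)cc(OCc9ccccc9)c([C@H]3c4c(OCc9ccccc9)cc(OCc9ccccc9)c(Br)c4O[C@H](c4cc(OCc9ccccc9)c(OCc9ccccc9)c(OCc9ccccc9)c4)[C@@H]3O)c2O[C@@H]1c1cc(OCc9ccccc9)c(OCc9ccccc9)c(OCc9ccccc9)c1)c1cc(OCc9ccccc9)c(OCc9ccccc9)c(OCc9ccccc9)c1 | intermediate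
19 | EGC-(4β→8)-EGCG-(4β→8)-EGC (CNP0278699.1) | O=C(O[C@@H]1[C@@H](c2c(O)cc(O)c3c2O[C@H](c2cc(O)c(O)c(O)c2)[C@H](O)C3)c2c(O)cc(O)c([C@H]3c4c(O)cc(O)cc4O[C@H](c4cc(O)c(O)c(O)c4)[C@@H]3O)c2O[C@@H]1c1cc(O)c(O)c(O)c1)c1cc(O)c(O)c(O)c1 | target

Total step count: 14. Longest linear sequence: 10 steps (steps 1, 2, 3, 4, 5, 6, 9, 10, 13, 14).

## Least certain steps and fallbacks

Step 9 (key step, new method).
- What may go wrong: poor facial selectivity if the acid and the M unit work against each other; loss of the cis relationship by bond rotation in a long-lived benzylic cation; consumption of the methide by Friedel–Crafts attack of ring A of another molecule or by self-dimerisation; acid-induced Z-to-E isomerisation or protodeboronation of 12.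
- Fallback (known chemistry): take unit B from the natural pool instead of building its ring C. TMSOTf-catalysed Friedel–Crafts coupling of 5 with an excess of 2 (CH2Cl2, −78 °C) lets C8 of 2 attack the C4 cation of 5 on the β face and gives 15 directly. It sets out from 5 and 2 and returns at 15; steps 4 to 10 are then not needed and no new compound is made. The same material would serve as an authentic sample for assigning the configuration of 15 from the main route.

Step 4.
- What may go wrong: alkylation at the position between the two benzyloxy groups, twofold alkylation of the very reactive phenol, or self-condensation of the cation with ring A of 5.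
- Fallback: let the nucleophile carry the one-carbon unit. Commercial 2,4,6-trihydroxybenzaldehyde is dibenzylated (BnBr, K2CO3, DMF; the hydroxyl chelated to the aldehyde reacts last) to 2,4-bis(benzyloxy)-6-hydroxybenzaldehyde F1. Its deactivated ring accepts only one alkyl group, and coupling with 5 (TMSOTf, CH2Cl2, large excess of F1) ortho to the hydroxyl gives 8 directly. It sets out from 5 and returns at 8; step 5 falls away. The price is a weaker nucleophile, hence the large excess.

Step 13.
- What may go wrong: competing attack at C6 of unit M or of unit B, twofold alkylation, slow reaction at the crowded C8, or acid-induced ionisation of the existing M–B bond.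
- Fallback: change the order so that each interflavan bond is made on a monomeric nucleophile.
  - First, 17 is coupled with an excess of 4 (TMSOTf, CH2Cl2, −78 °C) at C8 to give the T–M dimer [8-bromo-penta-O-benzyl-EGC]-(4β→8)-[octa-O-benzyl-EGCG] F2.
  - Second, DDQ and 2-ethoxyethanol oxidise the only C4 methylene (unit M; the tertiary C4–H of unit T is shielded by its two aryl groups) to give [8-bromo-penta-O-benzyl-EGC]-(4β→8)-[octa-O-benzyl-4β-(2-ethoxyethoxy)-EGCG] F3.
  - Third, TMSOTf-catalysed coupling of F3 with 2 gives 18.
  - It sets out from 17 and 4 and returns at 18. Unit B then comes from 2, so this fallback gives up the ring C built in step 9.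

Step 8.
- What may go wrong: incomplete Z selectivity or later Z-to-E isomerisation (the E isomer would give the 2,3-trans ring in step 9), or deactivation of the air-sensitive catalyst.
- Fallback: fix the geometry by syn addition of hydrogen. 11 is deprotonated (n-BuLi, THF, −78 °C), borylated with 2-isopropoxy-4,4,5,5-tetramethyl-1,3,2-dioxaborolane and released with HCl in Et2O to give 2-{[3,4,5-tris(benzyloxy)phenyl]ethynyl}-4,4,5,5-tetramethyl-1,3,2-dioxaborolane F4. Semi-hydrogenation (H2, Pd/CaCO3 poisoned with Pb(OAc)2, quinoline, 1,4-dioxane) gives 12. It sets out from 11 and returns at 12.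

## Further compounds

F0 | step 9 | none | none
F1 | step 4 | 2,4-bis(benzyloxy)-6-hydroxybenzaldehyde | O=Cc1c(O)cc(OCc2ccccc2)cc1OCc1ccccc1
F2 | step 13 | [8-bromo-penta-O-benzyl-EGC]-(4β→8)-[octa-O-benzyl-EGCG] | O=C(O[C@@H]1Cc2c(OCc9ccccc9)cc(OCc9ccccc9)c([C@H]3c4c(OCc9ccccc9)cc(OCc9ccccc9)c(Br)c4O[C@H](c4cc(OCc9ccccc9)c(OCc9ccccc9)c(OCc9ccccc9)c4)[C@@H]3O)c2O[C@@H]1c1cc(OCc9ccccc9)c(OCc9ccccc9)c(OCc9ccccc9)c1)c1cc(OCc9ccccc9)c(OCc9ccccc9)c(OCc9ccccc9)c1
F3 | step 13 | [8-bromo-penta-O-benzyl-EGC]-(4β→8)-[octa-O-benzyl-4β-(2-ethoxyethoxy)-EGCG] | O=C(O[C@@H]1[C@@H](OCCOCC)c2c(OCc9ccccc9)cc(OCc9ccccc9)c([C@H]3c4c(OCc9ccccc9)cc(OCc9ccccc9)c(Br)c4O[C@H](c4cc(OCc9ccccc9)c(OCc9ccccc9)c(OCc9ccccc9)c4)[C@@H]3O)c2O[C@@H]1c1cc(OCc9ccccc9)c(OCc9ccccc9)c(OCc9ccccc9)c1)c1cc(OCc9ccccc9)c(OCc9ccccc9)c(OCc9ccccc9)c1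
F4 | step 8 | 2-{[3,4,5-tris(benzyloxy)phenyl]ethynyl}-4,4,5,5-tetramethyl-1,3,2-dioxaborolane | CC1(C)OB(OC1(C)C)C#Cc1cc(OCc2ccccc2)c(OCc2ccccc2)c(OCc2ccccc2)c1
A1 | alternative 1 | methyl 5-(benzyloxy)-3-oxonon-4-enoate carrying the 3-O-TBS-penta-O-benzyl-EGC-4β-yl group on C2, a benzyloxy group on C8, and a triethylsilyloxy group and the 3,4,5-tris(benzyloxy)phenyl ring on C9 | COC(=O)C([C@H]1c2c(OCc9ccccc9)cc(OCc9ccccc9)cc2O[C@H](c2cc(OCc9ccccc9)c(OCc9ccccc9)c(OCc9ccccc9)c2)[C@@H]1O[Si](C)(C)C(C)(C)C)C(=O)C=C(OCc9ccccc9)CC[C@@H](OCc9ccccc9)[C@@H](O[Si](CC)(CC)CC)c1cc(OCc9ccccc9)c(OCc9ccccc9)c(OCc9ccccc9)c1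
A2 | alternative 1 | ring A resorcinol of unit B (C8a and C7 hydroxyls free, C5 benzyl ether) with unit M on C8 and the open ring C chain on C4a | Oc1c(C[C@@H](OCc9ccccc9)[C@@H](O[Si](CC)(CC)CC)c2cc(OCc9ccccc9)c(OCc9ccccc9)c(OCc9ccccc9)c2)c(OCc9ccccc9)cc(O)c1[C@H]1c2c(OCc9ccccc9)cc(OCc9ccccc9)cc2O[C@H](c2cc(OCc9ccccc9)c(OCc9ccccc9)c(OCc9ccccc9)c2)[C@@H]1O[Si](C)(C)C(C)(C)C
A3 | alternative 2 | (E)-3-(3-O-TBS-5,7,3',4',5'-penta-O-benzyl-EGC-8-yl)prop-2-enal | CC(C)(C)[Si](C)(C)O[C@@H]1Cc2c(OCc9ccccc9)cc(OCc9ccccc9)c(/C=C/C=O)c2O[C@@H]1c1cc(OCc9ccccc9)c(OCc9ccccc9)c(OCc9ccccc9)c1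
A4 | alternative 2 | 4-(3-O-TBS-penta-O-benzyl-EGC-8-yl)-5,7-bis(benzyloxy)chroman-2-ol, C4 as in unit T (lactol anomers) | CC(C)(C)[Si](C)(C)O[C@@H]1Cc2c(OCc9ccccc9)cc(OCc9ccccc9)c([C@H]3c4c(OCc9ccccc9)cc(OCc9ccccc9)cc4OC(O)C3)c2O[C@@H]1c1cc(OCc9ccccc9)c(OCc9ccccc9)c(OCc9ccccc9)c1
A5 | alternative 3 | 3-(benzyloxy)-4-[(E)-3-(3,4,5-tris(benzyloxy)phenyl)prop-2-enyl]cyclobut-2-en-1-one | O=C1C=C(OCc9ccccc9)C1C/C=C/c1cc(OCc9ccccc9)c(OCc9ccccc9)c(OCc9ccccc9)c1
A6 | alternative 3 | hexa-O-benzyl-EGC carrying a (triisopropylsiloxy)ethynyl group on C4 (β) | CC(C)[Si](C(C)C)(C(C)C)OC#C[C@H]3c4c(OCc9ccccc9)cc(OCc9ccccc9)cc4O[C@H](c4cc(OCc9ccccc9)c(OCc9ccccc9)c(OCc9ccccc9)c4)[C@@H]3OCc9ccccc9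
A7 | alternative 3 | ring A phenol of unit M (free at C8a only; C5 benzyl ether, C7 triisopropylsilyl ether) with unit T on C8 and the cinnamyl chain on C4a | Oc1c(C/C=C/c2cc(OCc9ccccc9)c(OCc9ccccc9)c(OCc9ccccc9)c2)c(OCc9ccccc9)cc(O[Si](C(C)C)(C(C)C)C(C)C)c1[C@H]3c4c(OCc9ccccc9)cc(OCc9ccccc9)cc4O[C@H](c4cc(OCc9ccccc9)c(OCc9ccccc9)c(OCc9ccccc9)c4)[C@@H]3OCc9ccccc9
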